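By the overall equation, substrate and partner leave in equal amounts, so c_partner − c_substrate should stay at its charged value: 0.0120 M in the ochre and amber flasks, 0.280 M in the grey flask. With that balance, a flask that obeys rate = K c_substrate c_partner integrates to one expression for K from a single substrate reading, the charge and the time.

in all of them: substrate 0.120 M
- ochre: partner 0.132 M
- grey: partner 0.400 M
- violet: partner 0.132 M; target 0.0360 M
- amber: partner 0.132 M; time 7.0 h

- ochre run (time / h: [substrate] / M): 0.27: 0.1140; 0.81: 0.1005; 1.5: 0.0885; 2.4: 0.0755; 3.5: 0.0675
- grey run (time / h: [substrate] / M): 0.27: 0.0980; 0.81: 0.0697; 1.5: 0.0469; 2.4: 0.0330; 3.5: 0.0251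
- violet run (time / h: [substrate] / M): 0.27: 0.1104; 0.81: 0.0957; 1.5: 0.0836; 2.4: 0.0737; 3.5: 0.0671

(each reading ± 6 × 10⁻⁴ M)

- Overall: substrate + partner -> target.
- Constant volume, constant temperature.
- "The second partner" is partner.
- An order is taken over about fifteen percent of the charge, up and down.

- the exponent of [partner] in the starting rate at the charge of the ochre run (at the point where two percent of the substrate have become target)
- substrate in the amber run at 7.0 h, as a share of the substrate charged

In the first instants, the violet flask, charged with target, has lost 0.00960 M of substrate at 0.27 h, more than the 0.00600 M lost by the ochre flask, so the charged target shows by the first reading. By 0.81 h, the integrated constant reads 1.80 M⁻¹ h⁻¹ in the ochre flask and 1.80 M⁻¹ h⁻¹ in the grey flask. One K across that change of partner makes my partner order close to one.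

In the middle, K begins to sink in the grey flask. At 2.4 h the grey flask reads 1.56 M⁻¹ h⁻¹. At the end of the readings, 3.5 h, the ochre flask reads 1.63 M⁻¹ h⁻¹, and this running constant is what I carry forward. The grey flask has reached 1.32 M⁻¹ h⁻¹, still sinking.

My first round holds the ochre value to 7.0 h and leaves 38.3 % substrate in the amber flask. That answer holds K fixed although the readings show it falling, so the second round puts in the grey value and gives 43.7 %, which I take as my estimate, and as a little low if K goes on sinking.

The forecast puts the partner order at 1.1 (0.8 to 1.4) and the amber share at 47 % (41 % to 53 %), higher than my second round, noting that “target seems to accelerate the reaction early on”.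

The flask gives 1.0 and 46.3 %, both inside those ranges.

    substrate + partner → target (1.678 M⁻¹ h⁻¹)
    target + partner → side product (4.968 M⁻¹ h⁻¹)
    substrate + partner + target → 2 target (25.63 M⁻² h⁻¹)
    2 partner → lost reagent (0.3672 M⁻¹ h⁻¹)

Put into the same expression, the amber share gives K = 1.19 M⁻¹ h⁻¹ at 7.0 h, below the grey reading. The step 2 partner → lost reagent removes partner outside the balance, so the expression counts partner that has gone, and substrate stays higher in the amber flask. The simulated amber run without that step ends at 40.9 % substrate, and its K at 7.0 h is 1.47 M⁻¹ h⁻¹.

All runs were generated by integration for an exercise; noise was put on by code.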